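Retrosynthetic overview
1. Daucane numbering is used. C1 is the quaternary ring-fusion carbon (methyl C15). C2 and C3 are the two CH2 groups of five-membered ring B, C4 is the isopropyl carbinol, C5 the ring-fusion CH and C6 the acyloxy carbon. C7–C10 complete seven-membered ring A (C8=C9, methyl C14 on C8).
2. Late cuts: the C6–O ester bond (Steglich coupling with acetate-masked p-coumaric acid) leads back to jaeschkeanadiol. The C4–isopropyl bond (organocerium addition) leads back to a trans-fused hydroazulen-4-one, so C4 is handled one oxidation level up.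
3. Key cut C3–C4: ring B is closed on a monocyclic cycloheptene by rhodium-catalysed intramolecular hydroacylation. This reverses the polarity of the formyl carbon C4 and adds its C–H bond across an unactivated vinyl group, with no reagent and no by-product.
4. Enabling feature: C4–C5–C1–C2=C3 is a 4-pentenal laid over the C5–C1 edge of ring A, with formyl and vinyl trans-diequatorial on neighbouring ring atoms. Quaternary C1 gives gem-disubstituent compression and leaves the vinyl group no allylic hydrogen, and the C6 oxygen sits β to C4 for chelation.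
5. Ring order: A first (ring-closing metathesis, C8=C9), B second (key step). Before that, the C1–C5 bond and both its stereocentres come from a chelated dianionic ester-enolate Claisen rearrangement steered by C6, the only purchased stereocentre.

Key step: step 9

Remark on the chemistry: the given structure is read as (3R,3aS,4S,8aR) in azulene numbering. This means a trans ring fusion, C4–OH cis to C15 and to C6 on ring B, and C6–O trans to C4 on ring A.

Step 1
Reactants: 1 pent-1-en-4-yne
Product: 4 (2E)-3-methylhexa-2,5-dien-1-ol, via alkenyldimethylalane 2 (not isolated), via lithium alkenylalanate 3 (not isolated)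
Conditions: Me3Al, Cp2ZrCl2 (0.2 equiv), CH2Cl2, 0 → 23 °C; n-BuLi, hexane, 0 °C; (CH2O)n, THF, 23 °C; H2O
Reagents that add atoms: trimethylaluminium C[Al](C)C; formaldehyde (from paraformaldehyde) C=O
Why: Negishi zirconium-catalysed carboalumination adds methyl and aluminium syn across the terminal alkyne with methyl on the internal carbon, which fixes the E geometry, and hydroxymethylation of the derived alanate with formaldehyde should retain it.

Step 2
Reactants: 5 ethyl (3R)-4-chloro-3-hydroxybutanoate
Product: 6 ethyl [(2R)-oxiran-2-yl]acetate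
Conditions: Ag2O, 1,2-dimethoxyethane, reflux
Reagents that add atoms: none
Why: Silver-assisted intramolecular Williamson-type epoxide closure works without base and so should avoid opening to the 4-hydroxycrotonate, and the stereocentre (future C6) is not touched.

Step 3
Reactants: 6 ethyl [(2R)-oxiran-2-yl]acetate
Product: 7 ethyl (3S)-3-hydroxy-5-methylhex-5-enoate
Conditions: isopropenylmagnesium bromide (1.5 equiv), CuI (0.15 equiv), THF, −40 → −20 °C; H2O
Reagents that add atoms: isopropenylmagnesium bromide CC(=C)[Mg]Br
Why: Copper-catalysed Grignard opening of a terminal epoxide goes to the unsubstituted carbon faster than to the ester at low temperature, and the C–O bond at the stereocentre stays intact so the descriptor changes only through the CIP ranking.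

Step 4
Reactants: 7 ethyl (3S)-3-hydroxy-5-methylhex-5-enoate; 4 (2E)-3-methylhexa-2,5-dien-1-ol
Product: 8 (2E)-3-methylhexa-2,5-dien-1-yl (3S)-3-hydroxy-5-methylhex-5-enoate
Conditions: ClBu2SnOSnBu2OH (5 mol %), toluene, reflux, EtOH removed over 4 Å sieves
Reagents that add atoms: none
Why: Distannoxane-catalysed transesterification is neutral, works with near-equimolar primary alcohol once ethanol is removed, and should leave the β-hydroxyl, the stereocentre and the alkene geometry alone.

Step 5
Reactants: 8 (2E)-3-methylhexa-2,5-dien-1-yl (3S)-3-hydroxy-5-methylhex-5-enoate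
Product: 10 (2S,3S)-3-hydroxy-5-methyl-2-[(3S)-3-methylhexa-1,5-dien-3-yl]hex-5-enoic acid, via dilithium alkoxide enolate 9 (not isolated)
Conditions: LiN(iPr)2 (2.3 equiv), THF, −78 °C; −78 → 23 °C, then 45 °C; 1 M HCl
Reagents that add atoms: none
Why: In this dianionic ester-enolate Claisen rearrangement (Ireland–Claisen family) the C6 alkoxide and the enolate oxygen share lithium in a six-membered chelate that puts C6 trans to the allyloxy oxygen and exposes the face anti to the methallyl group as in a Fráter–Seebach alkylation (sets C5 anti to C6–O), while the chair transition state of the E-alkene places the allyl chain equatorial and the methyl axial (sets quaternary C1).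

Step 6
Reactants: 10 (2S,3S)-3-hydroxy-5-methyl-2-[(3S)-3-methylhexa-1,5-dien-3-yl]hex-5-enoic acid
Product: 11 (2R,3S)-5-methyl-2-[(3S)-3-methylhexa-1,5-dien-3-yl]hex-5-ene-1,3-diol
Conditions: LiAlH4 (3 equiv), THF, 0 °C → reflux; H2O
Reagents that add atoms: none
Why: Hydride reduction of the carboxylic acid to the primary alcohol leaves isolated alkenes untouched and proceeds through a carboxylate that cannot epimerise C5.

Step 7
Reactants: 11 (2R,3S)-5-methyl-2-[(3S)-3-methylhexa-1,5-dien-3-yl]hex-5-ene-1,3-diol
Product: 12 (1S,6S,7R)-6-ethenyl-7-(hydroxymethyl)-3,6-dimethylcyclohept-3-en-1-ol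
Conditions: second-generation Grubbs catalyst (H2IMes)(PCy3)Cl2Ru=CHPh (5 mol %), CH2Cl2 (2 mM), reflux
Reagents that add atoms: none
Why: In this ring-closing metathesis the catalyst should load on the unhindered allyl terminus and close onto the methallyl group to give ring A with the trisubstituted C8=C9 alkene, whereas the vinyl group on quaternary C1 is too hindered to initiate and could meet the loaded carbene only through a cyclobutene.

Step 8
Reactants: 12 (1S,6S,7R)-6-ethenyl-7-(hydroxymethyl)-3,6-dimethylcyclohept-3-en-1-ol
Product: 13 (1S,2S,7S)-2-ethenyl-7-hydroxy-2,5-dimethylcyclohept-4-ene-1-carbaldehyde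
Conditions: TEMPO (0.1 equiv), PhI(OAc)2 (1.1 equiv), CH2Cl2, 23 °C
Reagents that add atoms: none
Why: The TEMPO oxoammonium oxidation takes the primary carbinol for steric reasons, spares the secondary C6 hydroxyl and the alkenes, and stops at the aldehyde, whose C5 already holds the more stable equatorial configuration.

Step 9
Reactants: 13 (1S,2S,7S)-2-ethenyl-7-hydroxy-2,5-dimethylcyclohept-4-ene-1-carbaldehyde
Product: 14 (3aR,8S,8aS)-8-hydroxy-3a,6-dimethyl-3,3a,4,7,8,8a-hexahydroazulen-1(2H)-one
Conditions: [Rh(nbd)(dppe)]BF4 (5 mol %, activated with H2, then Ar purge), acetone, 23 → 45 °C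
Reagents that add atoms: none
Why: The solvated cation [Rh(dppe)]+ (monovalent rhodium) inserts into the formyl C–H bond of 13 to give an acyl hydride of trivalent rhodium, so that C4, an electrophile in the aldehyde, becomes a metal-bound acyl donor; the vinyl group then binds, inserts into Rh–H with the metal going to the terminal carbon C3, and the six-membered acyl alkyl rhodacycle (Rh, C4, C5, C1, C2, C3) collapses by reductive elimination to the C3–C4 bond. The closest known reaction type is the intramolecular hydroacylation of 4-pentenals to cyclopentanones with cationic diphosphine rhodium catalysts, for which 2-substituted and 3,3-disubstituted substrates are established. Ring B is closed in a formally 5-endo-trig sense at the alkene, which is allowed here because the bond arises by reductive elimination from the six-membered metallacycle and not by direct attack on the π bond. No new stereocentre is formed: C1, C5 and C6 are carried through, and the trans ring fusion follows from the trans-diequatorial formyl and vinyl groups on ring A, with C5 already in its more stable equatorial configuration so that enolisation has nothing to erode. The step needs hydroacylation to win over decarbonylation and alkene migration and needs the vinyl group to win over C8=C9: quaternary C1 speeds insertion by gem-disubstituent compression and offers no allylic hydrogen for migration, the C6 hydroxyl can close a five-membered O–Rh chelate that occupies the site needed for CO extrusion, and the trisubstituted ring alkene could only react through a strained bridged metallacycle. The ketone that appears at C4 is exactly the handle needed for the last carbon–carbon bond and the last stereocentre.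

Step 10
Reactants: 14 (3aR,8S,8aS)-8-hydroxy-3a,6-dimethyl-3,3a,4,7,8,8a-hexahydroazulen-1(2H)-one
Product: 15 jaeschkeanadiol, (3R,3aS,4S,8aR)-6,8a-dimethyl-3-(propan-2-yl)-1,2,3a,4,5,8-hexahydroazulene-3,4-diol
Conditions: CeCl3 (4 equiv), iPrLi (4 equiv), THF, −78 °C; then 14, −78 → −40 °C; H2O
Reagents that add atoms: isopropyllithium [Li]C(C)C
Why: Organocerium 1,2-addition is weakly basic and should suppress enolisation, β-hydride reduction and retro-aldol opening of the cerium aldolate, and the nucleophile should enter C4 from the α face syn to H-5 because the β face is screened by the pseudo-axial C15 methyl and by C6, so that the hydroxyl ends β and the isopropyl group α.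

Step 11
Reactants: 15 jaeschkeanadiol; 16 (2E)-3-[4-(acetyloxy)phenyl]prop-2-enoic acid
Product: 17 (3R,3aS,4S,8aR)-3-hydroxy-6,8a-dimethyl-3-(propan-2-yl)-1,2,3,3a,4,5,8,8a-octahydroazulen-4-yl (2E)-3-[4-(acetyloxy)phenyl]prop-2-enoate
Conditions: DCC (1.5 equiv), DMAP (0.3 equiv), CH2Cl2, 23 °C
Reagents that add atoms: none
Why: Steglich esterification should acylate only the secondary C6 hydroxyl because the tertiary C4 hydroxyl is inert to carbodiimide and DMAP activation, and neither a stereocentre nor the E-cinnamate geometry is touched.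

Step 12
Reactants: 17 (3R,3aS,4S,8aR)-3-hydroxy-6,8a-dimethyl-3-(propan-2-yl)-1,2,3,3a,4,5,8,8a-octahydroazulen-4-yl (2E)-3-[4-(acetyloxy)phenyl]prop-2-enoate
Product: 18 target, (3R,3aS,4S,8aR)-3-hydroxy-6,8a-dimethyl-3-(propan-2-yl)-1,2,3,3a,4,5,8,8a-octahydroazulen-4-yl (2E)-3-(4-hydroxyphenyl)prop-2-enoate
Conditions: pyrrolidine (3 equiv), CH2Cl2, 0 → 23 °C
Reagents that add atoms: none
Why: Chemoselective aminolysis cleaves the activated aryl acetate much faster than the hindered, conjugated secondary alkyl cinnamate, so the phenol should be freed without loss of the C6 ester.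

Compound list
1 | pent-1-en-4-yne | C#CCC=C | starting material
2 | dimethyl[(1E)-2-methylpenta-1,4-dien-1-yl]alane | C=CC/C(C)=C/[Al](C)C | intermediate
3 | lithium butyl(dimethyl)[(1E)-2-methylpenta-1,4-dien-1-yl]alanate | [Li+].C=CC/C(C)=C/[Al-](C)(C)CCCC | intermediate
4 | (2E)-3-methylhexa-2,5-dien-1-ol | C=CC/C(C)=C/CO | intermediate
5 | ethyl (3R)-4-chloro-3-hydroxybutanoate | CCOC(=O)C[C@@H](O)CCl | starting material
6 | ethyl [(2R)-oxiran-2-yl]acetate | CCOC(=O)C[C@@H]1CO1 | intermediate
7 | ethyl (3S)-3-hydroxy-5-methylhex-5-enoate | CCOC(=O)C[C@@H](O)CC(C)=C | intermediate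
8 | (2E)-3-methylhexa-2,5-dien-1-yl (3S)-3-hydroxy-5-methylhex-5-enoate | C=CC/C(C)=C/COC(=O)C[C@@H](O)CC(C)=C | intermediate
9 | dilithium (1E,3S)-5-methyl-1-{[(2E)-3-methylhexa-2,5-dien-1-yl]oxy}hexa-1,5-diene-1,3-diolate | [Li+].[Li+].C=CC/C(C)=C/CO/C([O-])=C/[C@@H]([O-])CC(C)=C | intermediate
10 | (2S,3S)-3-hydroxy-5-methyl-2-[(3S)-3-methylhexa-1,5-dien-3-yl]hex-5-enoic acid | OC(=O)[C@H]([C@@H](O)CC(C)=C)[C@@](C)(CC=C)C=C | intermediate
11 | (2R,3S)-5-methyl-2-[(3S)-3-methylhexa-1,5-dien-3-yl]hex-5-ene-1,3-diol | OC[C@H]([C@@H](O)CC(C)=C)[C@@](C)(CC=C)C=C | intermediate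
12 | (1S,6S,7R)-6-ethenyl-7-(hydroxymethyl)-3,6-dimethylcyclohept-3-en-1-ol | CC1=CC[C@@](C)(C=C)[C@H](CO)[C@@H](O)C1 | intermediate
13 | (1S,2S,7S)-2-ethenyl-7-hydroxy-2,5-dimethylcyclohept-4-ene-1-carbaldehyde | CC1=CC[C@@](C)(C=C)[C@H](C=O)[C@@H](O)C1 | intermediate
14 | (3aR,8S,8aS)-8-hydroxy-3a,6-dimethyl-3,3a,4,7,8,8a-hexahydroazulen-1(2H)-one | CC1=CC[C@@]2(C)CCC(=O)[C@@H]2[C@@H](O)C1 | intermediate
15 | jaeschkeanadiol, (3R,3aS,4S,8aR)-6,8a-dimethyl-3-(propan-2-yl)-1,2,3a,4,5,8-hexahydroazulene-3,4-diol | CC1=CC[C@@]2(C)CC[C@@](O)(C(C)C)[C@@H]2[C@@H](O)C1 | intermediate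
16 | (2E)-3-[4-(acetyloxy)phenyl]prop-2-enoic acid | CC(=O)Oc1ccc(/C=C/C(O)=O)cc1 | starting material
17 | (3R,3aS,4S,8aR)-3-hydroxy-6,8a-dimethyl-3-(propan-2-yl)-1,2,3,3a,4,5,8,8a-octahydroazulen-4-yl (2E)-3-[4-(acetyloxy)phenyl]prop-2-enoate | CC1=CC[C@@]2(C)CC[C@@](O)(C(C)C)[C@@H]2[C@@H](OC(=O)/C=C/c2ccc(OC(C)=O)cc2)C1 | intermediate
18 | (3R,3aS,4S,8aR)-3-hydroxy-6,8a-dimethyl-3-(propan-2-yl)-1,2,3,3a,4,5,8,8a-octahydroazulen-4-yl (2E)-3-(4-hydroxyphenyl)prop-2-enoate | CC1=CC[C@@]2(C)CC[C@@](O)(C(C)C)[C@@H]2[C@@H](OC(=O)/C=C/c2ccc(O)cc2)C1 | target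

Total step count: 12. Longest linear sequence: 11 steps (5 → 18, steps 2 to 12).

Steps most likely to fail

Step 9 (key step).
- What may go wrong: the acyl rhodium hydride may extrude CO faster than the hindered vinyl group inserts. That strips C4 from the substrate and deactivates the catalyst as a carbonyl complex.
- Fallback: the same C3–C4 bond is made by cross-coupling of an acyl electrophile with an alkylborane. It sets out from 10.
- Ring-closing metathesis as in step 7 gives (1S,2S,7S)-2-ethenyl-7-hydroxy-2,5-dimethylcyclohept-4-ene-1-carboxylic acid F1.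
- PhSH, DCC and catalytic DMAP give the S-phenyl thioester F2.
- 9-BBN-H (2.2 equiv, THF) should add only to the vinyl group and cap the hydroxyl, giving the B-alkyl borane borinate F3.
- An intramolecular Liebeskind–Srogl ketone synthesis (Pd2(dba)3, P(2-furyl)3, copper thiophene-2-carboxylate Cu(O2CC4H3S), Cs2CO3, THF, 45 °C) with aqueous work-up comes back to the route at 14.

Step 5.
- What may go wrong: the dianion may fragment or lose its chelate before the slow rearrangement to a quaternary centre. Facial selectivity or the chair preference would then erode.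
- Fallback: substrate control is replaced by reagent control. It sets out from 8.
- TBSCl and imidazole give the tert-butyldimethylsilyl ether F4.
- Soft enolisation follows at −78 °C with a C2-symmetric 2-bromo-4,5-diphenyl-1,3-bis(arylsulfonyl)-1,3,2-diazaborolidine (the antipode matched to C6) and a tertiary amine. The amine and solvent are chosen so that C6 stands trans to the allyloxy oxygen.
- This gives a chiral boron ketene acetal that rearranges on warming (boron-enolate variant of the Ireland–Claisen rearrangement) to the silyloxy acid F5.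
- Bu4NF in THF comes back to the route at 10.

Step 10.
- What may go wrong: enolisation, β-hydride transfer from the secondary alkyl nucleophile or retro-aldol opening of ring A may outrun addition to the hindered ketone. Alternatively, the facial preference may be weak.
- Fallback: a smaller sp2 nucleophile without β-hydrogen is used, and the extra alkene is reduced afterwards. It sets out from 14.
- Isopropenylmagnesium bromide with LaCl3·2LiCl (THF, 0 °C) gives the isopropenyl diol F6.
- Hydrogenation with RhCl(PPh3)3 under H2 (1 atm, benzene) should take the 1,1-disubstituted alkene and spare the trisubstituted C8=C9. This comes back to the route at 15.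

Further compounds
F1 | step 9 | (1S,2S,7S)-2-ethenyl-7-hydroxy-2,5-dimethylcyclohept-4-ene-1-carboxylic acid | CC1=CC[C@@](C)(C=C)[C@H](C(O)=O)[C@@H](O)C1
F2 | step 9 | S-phenyl (1S,2S,7S)-2-ethenyl-7-hydroxy-2,5-dimethylcyclohept-4-ene-1-carbothioate | CC1=CC[C@@](C)(C=C)[C@H](C(=O)Sc2ccccc2)[C@@H](O)C1
F3 | step 9 | S-phenyl thioester bearing a 2-(9-borabicyclo[3.3.1]nonan-9-yl)ethyl group on C1 and a 9-borabicyclo[3.3.1]nonan-9-yloxy group on C6 | CC1=CC[C@@](C)(CCB2C3CCCC2CCC3)[C@H](C(=O)Sc2ccccc2)[C@@H](OB2C3CCCC2CCC3)C1
F4 | step 5 | (2E)-3-methylhexa-2,5-dien-1-yl (3S)-3-[(tert-butyldimethylsilyl)oxy]-5-methylhex-5-enoate | C=CC/C(C)=C/COC(=O)C[C@@H](O[Si](C)(C)C(C)(C)C)CC(C)=C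
F5 | step 5 | (2S,3S)-3-[(tert-butyldimethylsilyl)oxy]-5-methyl-2-[(3S)-3-methylhexa-1,5-dien-3-yl]hex-5-enoic acid | OC(=O)[C@H]([C@@H](O[Si](C)(C)C(C)(C)C)CC(C)=C)[C@@](C)(CC=C)C=C
F6 | step 10 | (3S,3aS,4S,8aR)-6,8a-dimethyl-3-(prop-1-en-2-yl)-1,2,3a,4,5,8-hexahydroazulene-3,4-diol | CC1=CC[C@@]2(C)CC[C@@](O)(C(C)=C)[C@@H]2[C@@H](O)C1
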